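**Retrosynthetic overview**
1. Target 22 comes from the cis-(3S,4S)-isoflavan-4-ol 20, whose ring B is a hydroquinone bis(benzyl ether): one hydrogenolysis removes the C4 oxygen and both benzyl groups, and Ag2O then gives the quinone.
2. C3 is set by catalyst-controlled transfer hydrogenation of the racemic isoflavanone 19 with dynamic kinetic resolution; 19 comes from isoflavone 15 by oxidative demethylation of ring B, reductive benzylation and conjugate reduction.
3. Structural feature: C2 of the pyran ring is a lone CH2 between O1 and C3. The pyran ring (the only ring made; rings A and B are bought as arenes) is therefore closed by inserting one carbon between the ring A phenol oxygen and the C3 methylene of deoxybenzoin 12, with the C4 carbonyl as a temporary handle.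
4. 12 comes from Friedel–Crafts acylation of 2,3,4-trimethoxyphenol with (pentamethoxyphenyl)acetic acid 10, made from pentamethoxybenzene 6 (lithiation, oxirane, oxidation), which comes from 3,4,5-trimethoxyphenol.

Key step: step 7

Remark: ring A of the final chroman is a 1,2,3,4-tetraoxygenated arene with a para O1/6-OMe pair and would itself be attacked by tetravalent cerium, so ring B is oxidised at the isoflavone stage, where the C4 carbonyl deactivates ring A, and the quinone is carried on as the bis(benzyl ether) of its hydroquinone.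
Remark: 2,3,4-trimethoxyphenol (11) is taken as a purchasable compound.

**Route**

Step 1
Reactants: 1 3,4,5-trimethoxyphenol
Product: 2 1,2,3,5-tetramethoxybenzene
Conditions: MeI, K2CO3, acetone, reflux
Reagents that add atoms: iodomethane, CI
Why: Williamson O-methylation of the phenoxide is the only reaction open to this substrate.

Step 2
Reactants: 2 1,2,3,5-tetramethoxybenzene
Product: 5 2,3,4,6-tetramethoxyphenol, via aryllithium 3 (not isolated), via dimethyl arylboronate 4 (not isolated)
Conditions: n-BuLi, THF, 0 °C to 25 °C; B(OMe)3, −78 °C to 25 °C; AcOH, 30% H2O2, 0 °C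
Reagents that add atoms: hydrogen peroxide, OO
Why: Directed ortho-lithiation at one of the two equivalent C–H positions (each flanked by two methoxy groups), borylation and peroxide oxidation of the C–B bond with 1,2-aryl shift should give the phenol.

Step 3
Reactants: 5 2,3,4,6-tetramethoxyphenol
Product: 6 pentamethoxybenzene
Conditions: MeI, K2CO3, DMF, 25 °C
Reagents that add atoms: iodomethane, CI
Why: Williamson O-methylation of the hindered but unhindered-at-oxygen phenoxide should proceed cleanly in a dipolar aprotic solvent.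

Step 4
Reactants: 6 pentamethoxybenzene
Product: 8 2-(pentamethoxyphenyl)ethanol, via pentamethoxyphenyllithium 7 (not isolated)
Conditions: n-BuLi, THF, 0 °C to 25 °C; oxirane (THF solution), −20 °C to 25 °C; H2O
Reagents that add atoms: oxirane, C1CO1
Why: Ortho-lithiation at the single ring C–H, which lies between two methoxy groups, followed by SN2 opening of the epoxide by the aryllithium should install the two-carbon chain.

Step 5
Reactants: 8 2-(pentamethoxyphenyl)ethanol
Product: 10 (pentamethoxyphenyl)acetic acid, via arylacetaldehyde 9 (not isolated)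
Conditions: TEMPO (cat.), NaOCl (cat.), NaClO2, MeCN/phosphate buffer pH 6.7, 35 °C
Reagents that add atoms: sodium chlorite, [Na+].[O-]Cl=O
Why: Anelli-type oxoammonium oxidation to the aldehyde and Pinnick-type chlorite oxidation in the same flask should give the acid, and the fully substituted arene has no free position for chlorination.

Step 6
Reactants: 10 (pentamethoxyphenyl)acetic acid; 11 2,3,4-trimethoxyphenol
Product: 12 1-(2-hydroxy-3,4,5-trimethoxyphenyl)-2-(pentamethoxyphenyl)ethanone
Conditions: BF3·OEt2 (neat), 85 °C; then aq NaOAc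
Reagents that add atoms: none
Why: Friedel–Crafts acylation of the phenol (through the aryl ester and a Fries-type shift) should occur at C6, the only free position ortho to the hydroxyl, and is driven by the BF2 chelate of the ortho-hydroxy ketone.

Step 7
Reactants: 12 1-(2-hydroxy-3,4,5-trimethoxyphenyl)-2-(pentamethoxyphenyl)ethanone
Product: 15 6,7,8-trimethoxy-3-(pentamethoxyphenyl)-4H-chromen-4-one, via enaminone 13 (not isolated), via 2-(dimethylamino)chromanone 14 (not isolated)
Conditions: Me2NCH(OMe)2 (3 equiv), toluene, 100 °C; then AcOH, 60 °C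
Reagents that add atoms: N,N-dimethylformamide dimethyl acetal, COC(OC)N(C)C
Why: The acetal ionises to the methoxy(dimethylamino)carbenium ion and methoxide, the ketone enolises at the C3 methylene (activated by the C4 carbonyl and ring B), and C-attack on the iminium carbon with loss of methanol gives enaminone 13 (new C2–C3 bond). The ring A phenol then adds to the enaminone β-carbon (C2) in a 6-endo-trig oxa-Michael addition to give aminal 14, and loss of dimethylamine closes the pyranone (new O1–C2 bond). This is the standard formamide-acetal synthesis of isoflavones from 2-hydroxydeoxybenzoins, applied here to a ring B with both ortho positions substituted. No stereocenter is formed. The step needs C- rather than O-functionalisation: the methylene is the only doubly activated C–H site, the phenol is held in a hydrogen bond to the ketone, and any O-adduct of the phenol forms reversibly, whereas enaminone formation and ring closure are each driven forward by loss of a volatile fragment and formation of the conjugated 4-pyranone.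

Step 8
Reactants: 15 6,7,8-trimethoxy-3-(pentamethoxyphenyl)-4H-chromen-4-one
Product: 16 2,3,5-trimethoxy-6-(6,7,8-trimethoxy-4-oxo-4H-chromen-3-yl)cyclohexa-2,5-diene-1,4-dione
Conditions: (NH4)2Ce(NO3)6 (2.5 equiv), MeCN/H2O, 0 °C
Reagents that add atoms: water, O
Why: Oxidative demethylation by tetravalent cerium should take place on ring B only, because ring A is deactivated by the conjugated C4 carbonyl, and the two para-dimethoxy pairs of ring B are symmetry-equivalent so only one para-quinone can form.

Step 9
Reactants: 16 2,3,5-trimethoxy-6-(6,7,8-trimethoxy-4-oxo-4H-chromen-3-yl)cyclohexa-2,5-diene-1,4-dione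
Product: 18 3-[2,5-bis(benzyloxy)-3,4,6-trimethoxyphenyl]-6,7,8-trimethoxy-4H-chromen-4-one, via hydroquinone 17 (not isolated)
Conditions: Na2S2O4, EtOAc/H2O, 25 °C; then BnBr, K2CO3, DMF, 25 °C to 50 °C (under Ar)
Reagents that add atoms: benzyl bromide, BrCc1ccccc1
Why: Dithionite reduction of the quinone and Williamson benzylation of both phenols should mask ring B in a form that survives hydride and transfer-hydrogenation conditions and is released by hydrogenolysis.

Step 10
Reactants: 18 3-[2,5-bis(benzyloxy)-3,4,6-trimethoxyphenyl]-6,7,8-trimethoxy-4H-chromen-4-one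
Product: 19 rac-3-[2,5-bis(benzyloxy)-3,4,6-trimethoxyphenyl]-6,7,8-trimethoxychroman-4-one
Conditions: LiBH(s-Bu)3 (1.2 equiv), THF, −78 °C; then H2O
Reagents that add atoms: none
Why: Conjugate (1,4) hydride addition to the unhindered C2 of the chromone gives an enolate that masks the C4 carbonyl until work-up, where protonation should give the racemic isoflavanone.

Step 11
Reactants: 19 rac-3-[2,5-bis(benzyloxy)-3,4,6-trimethoxyphenyl]-6,7,8-trimethoxychroman-4-one
Product: 20 (3S,4S)-3-[2,5-bis(benzyloxy)-3,4,6-trimethoxyphenyl]-6,7,8-trimethoxychroman-4-ol (cis)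
Conditions: RuCl(p-cymene)[(S,S)-TsDPEN] (2 mol %), HCO2H, Et3N (excess), EtOAc, 40 °C
Reagents that add atoms: none
Why: In this Noyori–Ikariya transfer hydrogenation with dynamic kinetic resolution, C3 epimerises through the enol under the amine conditions while the (S,S)-catalyst delivers hydride to the C4 face that gives the 4S carbinol (as with 4-chromanone) and anti to the C3 aryl group, so the 3S ketone should be reduced faster and the cis-(3S,4S) alcohol should result.

Step 12
Reactants: 20 (3S,4S)-3-[2,5-bis(benzyloxy)-3,4,6-trimethoxyphenyl]-6,7,8-trimethoxychroman-4-ol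
Product: 22 2,3,5-trimethoxy-6-[(3S)-6,7,8-trimethoxychroman-3-yl]cyclohexa-2,5-diene-1,4-dione, via hydroquinone 21 (not isolated)
Conditions: H2 (1 atm), 10% Pd/C, EtOAc/AcOH, 25 °C; filter under Ar, concentrate; Ag2O, Na2SO4, Et2O, 25 °C
Reagents that add atoms: none
Why: Hydrogenolysis should cleave both benzyl ethers and the C4 benzylic C–O bond (activated by O1 and the para 7-methoxy group) without touching C3, and Ag2O then oxidises only the free hydroquinone, leaving the ring A ethers intact.

**Compound list**
1 | 3,4,5-trimethoxyphenol | COc1cc(O)cc(OC)c1OC | starting material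
2 | 1,2,3,5-tetramethoxybenzene | COc1cc(OC)cc(OC)c1OC | intermediate
3 | (2,3,4,6-tetramethoxyphenyl)lithium | [Li]c1c(OC)cc(OC)c(OC)c1OC | intermediate
4 | dimethyl (2,3,4,6-tetramethoxyphenyl)boronate | COB(OC)c1c(OC)cc(OC)c(OC)c1OC | intermediate
5 | 2,3,4,6-tetramethoxyphenol | COc1cc(OC)c(OC)c(OC)c1O | intermediate
6 | pentamethoxybenzene | COc1cc(OC)c(OC)c(OC)c1OC | intermediate
7 | (pentamethoxyphenyl)lithium | [Li]c1c(OC)c(OC)c(OC)c(OC)c1OC | intermediate
8 | 2-(pentamethoxyphenyl)ethanol | COc1c(OC)c(OC)c(OC)c(OC)c1CCO | intermediate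
9 | (pentamethoxyphenyl)acetaldehyde | COc1c(OC)c(OC)c(OC)c(OC)c1CC=O | intermediate
10 | (pentamethoxyphenyl)acetic acid | COc1c(OC)c(OC)c(OC)c(OC)c1CC(=O)O | intermediate
11 | 2,3,4-trimethoxyphenol | COc1ccc(O)c(OC)c1OC | starting material
12 | 1-(2-hydroxy-3,4,5-trimethoxyphenyl)-2-(pentamethoxyphenyl)ethanone | COc1c(OC)c(OC)c(OC)c(OC)c1CC(=O)c1cc(OC)c(OC)c(OC)c1O | intermediate
13 | 3-(dimethylamino)-1-(2-hydroxy-3,4,5-trimethoxyphenyl)-2-(pentamethoxyphenyl)prop-2-en-1-one | CN(C)C=C(C(=O)c1cc(OC)c(OC)c(OC)c1O)c1c(OC)c(OC)c(OC)c(OC)c1OC | intermediate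
14 | 2-(dimethylamino)-6,7,8-trimethoxy-3-(pentamethoxyphenyl)chroman-4-one | CN(C)C1Oc2c(OC)c(OC)c(OC)cc2C(=O)C1c1c(OC)c(OC)c(OC)c(OC)c1OC | intermediate
15 | 6,7,8-trimethoxy-3-(pentamethoxyphenyl)-4H-chromen-4-one | COc1c(OC)c(OC)c(OC)c(OC)c1C1=COc2c(OC)c(OC)c(OC)cc2C1=O | intermediate
16 | 2,3,5-trimethoxy-6-(6,7,8-trimethoxy-4-oxo-4H-chromen-3-yl)cyclohexa-2,5-diene-1,4-dione | COC1=C(OC)C(=O)C(=C(OC)C1=O)C1=COc2c(OC)c(OC)c(OC)cc2C1=O | intermediate
17 | 3-(2,5-dihydroxy-3,4,6-trimethoxyphenyl)-6,7,8-trimethoxy-4H-chromen-4-one | COc1cc2C(=O)C(=COc2c(OC)c1OC)c1c(O)c(OC)c(OC)c(O)c1OC | intermediate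
18 | 3-[2,5-bis(benzyloxy)-3,4,6-trimethoxyphenyl]-6,7,8-trimethoxy-4H-chromen-4-one | COc1cc2C(=O)C(=COc2c(OC)c1OC)c1c(OCc2ccccc2)c(OC)c(OC)c(OCc2ccccc2)c1OC | intermediate
19 | rac-3-[2,5-bis(benzyloxy)-3,4,6-trimethoxyphenyl]-6,7,8-trimethoxychroman-4-one | COc1cc2C(=O)C(COc2c(OC)c1OC)c1c(OCc2ccccc2)c(OC)c(OC)c(OCc2ccccc2)c1OC | intermediate
20 | (3S,4S)-3-[2,5-bis(benzyloxy)-3,4,6-trimethoxyphenyl]-6,7,8-trimethoxychroman-4-ol | COc1cc2[C@@H](O)[C@H](COc2c(OC)c1OC)c1c(OCc2ccccc2)c(OC)c(OC)c(OCc2ccccc2)c1OC | intermediate
21 | 2,3,5-trimethoxy-6-[(3S)-6,7,8-trimethoxychroman-3-yl]benzene-1,4-diol | COc1cc2C[C@H](COc2c(OC)c1OC)c1c(O)c(OC)c(OC)c(O)c1OC | intermediate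
22 | 2,3,5-trimethoxy-6-[(3S)-6,7,8-trimethoxychroman-3-yl]cyclohexa-2,5-diene-1,4-dione | COC1=C(OC)C(=O)C([C@H]2COc3c(cc(OC)c(OC)c3OC)C2)=C(OC)C1=O | target

**Step count**
Total steps: 12. Longest linear sequence: 12 steps (1 to 22); 11 enters at step 6 without prior steps.

**Steps most likely to fail**

Step 11. Epimerisation at C3 of the crowded 3-aryl chromanone may be slower than hydride transfer, so the reaction would behave as a simple kinetic resolution and stall near half conversion or give cis/trans mixtures. The 2'-benzyloxy and 6'-methoxy groups may also block approach of the ruthenium hydride. The fallback sets C3 by alkene hydrogenation instead of ketone reduction and sets out from 19. NaBH4 in MeOH/THF should give rac-3-[2,5-bis(benzyloxy)-3,4,6-trimethoxyphenyl]-6,7,8-trimethoxychroman-4-ol F1 as a diastereomer mixture. Acid-catalysed dehydration (p-TsOH cat., toluene, 60 °C) should then give 3-[2,5-bis(benzyloxy)-3,4,6-trimethoxyphenyl]-6,7,8-trimethoxy-2H-chromene F2. Asymmetric hydrogenation of this trisubstituted cyclic alkene with a cationic iridium phosphinooxazoline complex, [Ir(cod)(PHOX)][B(3,5-(CF3)2C6H3)4], under H2 in CH2Cl2 should give (3S)-3-[2,5-bis(benzyloxy)-3,4,6-trimethoxyphenyl]-6,7,8-trimethoxychroman F3; the ligand enantiomer would be chosen to deliver the 3S product. Neutral hydrogenolysis (H2, Pd/C, EtOAc) removes the benzyl groups and returns to the route at hydroquinone 21, which is oxidised to 22 as in step 12.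

Step 7. Condensation at the methylene carbon, which is shielded by both ortho-methoxy groups of ring B, may be slow enough that O-methylation of the ring A phenol by the acetal takes over, or the sequence may stall at the open enaminone. The fallback reverses the order of bond formation (O1–C2 first, C2–C3 second) by a Baker–Ollis-type ethoxalyl annulation and sets out from 12. Ethyl chlorooxoacetate in pyridine (0 °C to 25 °C) should acylate the phenol, and intramolecular aldol condensation of the methylene onto the keto ester with dehydration should give ethyl 6,7,8-trimethoxy-4-oxo-3-(pentamethoxyphenyl)-4H-chromene-2-carboxylate F4. Acid hydrolysis (aq HCl/AcOH, 80 °C) should give 6,7,8-trimethoxy-4-oxo-3-(pentamethoxyphenyl)-4H-chromene-2-carboxylic acid F5. Thermal decarboxylation (Cu powder, quinoline, 190 °C) returns to the route at isoflavone 15.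

Step 12. In acidic medium the C4 cation, stabilised by O1 and the 7-methoxy group, may lose H-3 to give the achiral 2H-chromene, which would then be hydrogenated without control and erode the C3 configuration. The fallback removes the C4 oxygen by a radical path that cannot involve C3 (Barton–McCombie deoxygenation) and sets out from 20. NaH, CS2 and MeI in THF should give O-[(3S,4S)-3-[2,5-bis(benzyloxy)-3,4,6-trimethoxyphenyl]-6,7,8-trimethoxychroman-4-yl] S-methyl carbonodithioate F6; syn-elimination towards C3 is not available because H-3 is anti to the C4 oxygen. Bu3SnH and AIBN in toluene at 90 °C should then give the (3S)-isoflavan bis(benzyl ether) F3, the same compound as in the fallback to step 11. Neutral hydrogenolysis (H2, Pd/C, EtOAc) returns to the route at hydroquinone 21, followed by Ag2O oxidation to 22.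

**Further compounds**
F1 | step 11 | rac-3-[2,5-bis(benzyloxy)-3,4,6-trimethoxyphenyl]-6,7,8-trimethoxychroman-4-ol (diastereomer mixture) | COc1cc2C(O)C(COc2c(OC)c1OC)c1c(OCc2ccccc2)c(OC)c(OC)c(OCc2ccccc2)c1OC
F2 | step 11 | 3-[2,5-bis(benzyloxy)-3,4,6-trimethoxyphenyl]-6,7,8-trimethoxy-2H-chromene | COc1cc2C=C(COc2c(OC)c1OC)c1c(OCc2ccccc2)c(OC)c(OC)c(OCc2ccccc2)c1OC
F3 | step 11 | (3S)-3-[2,5-bis(benzyloxy)-3,4,6-trimethoxyphenyl]-6,7,8-trimethoxychroman | COc1cc2C[C@H](COc2c(OC)c1OC)c1c(OCc2ccccc2)c(OC)c(OC)c(OCc2ccccc2)c1OC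
F4 | step 7 | ethyl 6,7,8-trimethoxy-4-oxo-3-(pentamethoxyphenyl)-4H-chromene-2-carboxylate | CCOC(=O)C1=C(C(=O)c2cc(OC)c(OC)c(OC)c2O1)c1c(OC)c(OC)c(OC)c(OC)c1OC
F5 | step 7 | 6,7,8-trimethoxy-4-oxo-3-(pentamethoxyphenyl)-4H-chromene-2-carboxylic acid | OC(=O)C1=C(C(=O)c2cc(OC)c(OC)c(OC)c2O1)c1c(OC)c(OC)c(OC)c(OC)c1OC
F6 | step 12 | O-[(3S,4S)-3-[2,5-bis(benzyloxy)-3,4,6-trimethoxyphenyl]-6,7,8-trimethoxychroman-4-yl] S-methyl carbonodithioate | COc1cc2[C@@H](OC(=S)SC)[C@H](COc2c(OC)c1OC)c1c(OCc2ccccc2)c(OC)c(OC)c(OCc2ccccc2)c1OC
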